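The furofuran (7R,8S,7'R,8'S) is cut at C7–C8 and C7'–C8'. The feature exploited is the vicinal C8/C8' pair: when C9 and C9' are tied through oxygen into a five-membered lactone, C7 and C7' sit trans on it, although rings A (C7–O2–C9'–C8'–C8) and B (C7'–O7–C9–C8–C8') are cis-fused. C8/C8' therefore map onto the β/α carbons of (5S)-5-menthyloxybutenolide. In one operation a lithiated aryl dithiane (masked C7 acyl anion) adds 1,4 and the enolate is trapped by 3,4,5-trimethoxybenzaldehyde, forming both bonds and both ring-fusion stereocentres. The precursor is the 1,3-dithiane of 4-benzyloxy-3,5-dimethoxybenzaldehyde.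

Key step: step 2

Numbering: C7/C8/C9 are ArCH–O, ring-fusion CH and OCH2 of the 4-hydroxy-3,5-dimethoxyphenyl half; C7'/C8'/C9' are the same positions in the 3,4,5-trimethoxyphenyl half.

Assumption: the C7' carbinol of 8, 9 and 10 and the C7 carbinol of 10 are carried as epimer mixtures and left undefined in names and SMILES, because both centres are ionised and re-set in step 5.

Step 1
Reactants: 1 4-(benzyloxy)-3,5-dimethoxybenzaldehyde; 2 propane-1,3-dithiol
Product: 3 2-[4-(benzyloxy)-3,5-dimethoxyphenyl]-1,3-dithiane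
Conditions: BF3·OEt2 (cat.), CH2Cl2, 0 °C to rt
Reagents that add atoms: none
Why: Lewis-acid-catalysed dithioacetalisation of an aromatic aldehyde is routine, the aryl benzyl and methyl ethers are inert to catalytic BF3·OEt2 at this temperature, and no stereocentre is formed.

Step 2
Reactants: 3 2-[4-(benzyloxy)-3,5-dimethoxyphenyl]-1,3-dithiane; 4 (5S)-5-[(1S,2R,5S)-menthyloxy]furan-2(5H)-one; 5 3,4,5-trimethoxybenzaldehyde
Product: 8 (3R,4S,5S)-4-{2-[4-(benzyloxy)-3,5-dimethoxyphenyl]-1,3-dithian-2-yl}-3-[hydroxy(3,4,5-trimethoxyphenyl)methyl]-5-[(1S,2R,5S)-menthyloxy]dihydrofuran-2(3H)-one, via 2-lithio-2-aryl-1,3-dithiane 6 (not isolated), via lithium lactone enolate 7 (not isolated)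
Conditions: n-BuLi (1.05 equiv), THF, −78 to −20 °C; then 4, −78 °C; then 5, −78 °C; AcOH, −78 °C
Reagents that add atoms: none
Why: n-BuLi removes the C2 proton of 3 to give the sulfur-stabilised carbanion 6, an acyl-anion equivalent for C7 (dithiane umpolung), which adds in Michael fashion to the β-carbon of 4 (C4 of the furanone, the future C8) to give lithium enolate 7; 7 then attacks the carbonyl of 5 in an aldol addition through its α-carbon (future C8'), so C7–C8 and C7'–C8' form in one flask. The closest known reaction type is the tandem conjugate addition–electrophile trapping of lithiated 2-aryl-1,3-dithianes on 5-alkoxy-2(5H)-furanones, here with an aldehyde as the electrophile. No ring of the target is closed; the lactone is only a scaffold that is reduced away in step 4. C8 (4S in 8) is set by attack on the face of the flat butenolide opposite the menthyloxy group on the neighbouring acetal carbon (future C9), and C8' (3R) by approach of the aldehyde anti to the bulky dithianyl group just installed, which gives the 3,4-trans lactone and hence the 8S,8'S pair of the target; the C7' carbinol forms without control, which is harmless because that centre is ionised in step 5. The step needs 1,4- rather than 1,2-regioselectivity, which the soft, hindered aryl dithiane anion and the unhindered, doubly activated β-carbon provide, and it needs the aldolate to be kept from retro-aldol, which the cold AcOH quench secures.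

Step 3
Reactants: 8 dithianyl lactone adduct
Product: 9 (3R,4S,5S)-4-[4-(benzyloxy)-3,5-dimethoxybenzoyl]-3-[hydroxy(3,4,5-trimethoxyphenyl)methyl]-5-[(1S,2R,5S)-menthyloxy]dihydrofuran-2(3H)-one
Conditions: HgO, BF3·OEt2, THF–H2O, rt
Reagents that add atoms: water, O
Why: Mercury-promoted dithioketal hydrolysis: thiophilic divalent mercury, assisted by BF3·OEt2, opens the dithiane to a thionium ion that water converts into the aryl ketone, while the acyloxy acetal, the lactone and the free carbinol are expected to persist; no stereocentre is created and the trans C8/C8' arrangement is the preferred one should C8 enolise.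

Step 4
Reactants: 9 keto lactone
Product: 10 (2S,3S)-1-[4-(benzyloxy)-3,5-dimethoxyphenyl]-2,3-bis(hydroxymethyl)-4-(3,4,5-trimethoxyphenyl)butane-1,4-diol
Conditions: LiAlH4 (excess), THF, 0 °C to rt; then H2O
Reagents that add atoms: none
Why: Hydride reduction with LiAlH4 converts the ketone into the C7 carbinol and reduces both termini of the acyloxy-acetal lactone (the C9' carbonyl, and the C9 acetal carbon once ring opening and loss of menthoxide unmask it as an aldehyde) to CH2OH; C8 and C8' are not touched and the new C7 carbinol may form as a mixture.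

Step 5
Reactants: 10 tetraol
Product: 11 (1R,3aS,4R,6aS)-1-[4-(benzyloxy)-3,5-dimethoxyphenyl]-4-(3,4,5-trimethoxyphenyl)tetrahydro-1H,3H-furo[3,4-c]furan
Conditions: p-TsOH·H2O (cat.), CH2Cl2, 0 °C to rt, short reaction time; NaHCO3 quench
Reagents that add atoms: none
Why: Acid-catalysed double cyclodehydration (SN1 etherification): each benzylic carbinol ionises to an alkoxy-stabilised benzylic cation that is captured by the γ-hydroxymethyl group (C9'–OH at C7 closes ring A, C9–OH at C7' closes ring B), and because each cation reacts from the conformer in which the C8–H or C8'–H bond eclipses the aryl plane to minimise allylic strain, both aryl groups should end exo (7R,7'R) whatever the carbinol configurations were, the cis ring fusion being dictated by the fixed 8S,8'S centres.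

Step 6
Reactants: 11 O-benzyl furofuran
Product: 12 4-[(1R,3aS,4R,6aS)-4-(3,4,5-trimethoxyphenyl)tetrahydro-1H,3H-furo[3,4-c]furan-1-yl]-2,6-dimethoxyphenol
Conditions: H2 (1 atm), 10% Pd/C, EtOAc, rt, stopped after one equivalent of H2
Reagents that add atoms: none
Why: Catalytic hydrogenolysis cleaves the aryl benzyl ether much faster than the dialkyl benzylic C7–O and C7'–O bonds of the furofuran under neutral conditions, so the phenol should be released without ring opening or change at any stereocentre.

Compound list
1 | 4-(benzyloxy)-3,5-dimethoxybenzaldehyde | COc1cc(C=O)cc(OC)c1OCc1ccccc1 | starting material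
2 | propane-1,3-dithiol | SCCCS | starting material
3 | 2-[4-(benzyloxy)-3,5-dimethoxyphenyl]-1,3-dithiane | COc1cc(C2SCCCS2)cc(OC)c1OCc1ccccc1 | intermediate
4 | (5S)-5-{[(1S,2R,5S)-5-methyl-2-(propan-2-yl)cyclohexyl]oxy}furan-2(5H)-one, i.e. (5S)-5-(d-menthyloxy)-2(5H)-furanone | O=C1C=C[C@H](O1)O[C@H]1C[C@@H](C)CC[C@@H]1C(C)C | starting material
5 | 3,4,5-trimethoxybenzaldehyde | COc1cc(C=O)cc(OC)c1OC | starting material
6 | 2-[4-(benzyloxy)-3,5-dimethoxyphenyl]-2-lithio-1,3-dithiane (not isolated) | COc1cc(C2([Li])SCCCS2)cc(OC)c1OCc1ccccc1 | intermediate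
7 | lithium (4S,5S)-4-{2-[4-(benzyloxy)-3,5-dimethoxyphenyl]-1,3-dithian-2-yl}-5-[(1S,2R,5S)-menthyloxy]-4,5-dihydrofuran-2-olate (not isolated) | [Li]OC1=C[C@H](C2(c3cc(OC)c(OCc4ccccc4)c(OC)c3)SCCCS2)[C@@H](O[C@H]2C[C@@H](C)CC[C@@H]2C(C)C)O1 | intermediate
8 | (3R,4S,5S)-4-{2-[4-(benzyloxy)-3,5-dimethoxyphenyl]-1,3-dithian-2-yl}-3-[hydroxy(3,4,5-trimethoxyphenyl)methyl]-5-[(1S,2R,5S)-menthyloxy]dihydrofuran-2(3H)-one | O=C1O[C@H](O[C@H]2C[C@@H](C)CC[C@@H]2C(C)C)[C@@H](C2(c3cc(OC)c(OCc4ccccc4)c(OC)c3)SCCCS2)[C@@H]1C(O)c1cc(OC)c(OC)c(OC)c1 | intermediate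
9 | (3R,4S,5S)-4-[4-(benzyloxy)-3,5-dimethoxybenzoyl]-3-[hydroxy(3,4,5-trimethoxyphenyl)methyl]-5-[(1S,2R,5S)-menthyloxy]dihydrofuran-2(3H)-one | O=C1O[C@H](O[C@H]2C[C@@H](C)CC[C@@H]2C(C)C)[C@@H](C(=O)c2cc(OC)c(OCc3ccccc3)c(OC)c2)[C@@H]1C(O)c1cc(OC)c(OC)c(OC)c1 | intermediate
10 | (2S,3S)-1-[4-(benzyloxy)-3,5-dimethoxyphenyl]-2,3-bis(hydroxymethyl)-4-(3,4,5-trimethoxyphenyl)butane-1,4-diol | OC[C@@H](C(O)c1cc(OC)c(OCc2ccccc2)c(OC)c1)[C@@H](CO)C(O)c1cc(OC)c(OC)c(OC)c1 | intermediate
11 | (1R,3aS,4R,6aS)-1-[4-(benzyloxy)-3,5-dimethoxyphenyl]-4-(3,4,5-trimethoxyphenyl)tetrahydro-1H,3H-furo[3,4-c]furan | COc1cc([C@@H]2OC[C@@H]3[C@H]2CO[C@H]3c2cc(OC)c(OC)c(OC)c2)cc(OC)c1OCc1ccccc1 | intermediate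
12 | 4-[(1R,3aS,4R,6aS)-4-(3,4,5-trimethoxyphenyl)tetrahydro-1H,3H-furo[3,4-c]furan-1-yl]-2,6-dimethoxyphenol (7R,8S,7'R,8'S) | COc1cc([C@@H]2OC[C@@H]3[C@H]2CO[C@H]3c2cc(OC)c(OC)c(OC)c2)cc(OC)c1O | target

Total step count: 6. Longest linear sequence: 6 steps (1 → 3 → 8 → 9 → 10 → 11 → 12).

Steps most likely to fail

Step 2. The capture of the hindered lactone enolate by the aldehyde may be slow or reversible (retro-aldol on warming, or protonation instead of aldol), so that only the C7–C8 bond survives; attack of the dithiane anion on the lactone carbonyl is the lesser danger. The fallback sets out from 3 and 4 and separates the two bond formations. The conjugate addition is run alone (n-BuLi, THF, −78 °C, then 4, AcOH quench) and the conjugate adduct lactone F1 is isolated. F1 is then re-enolised with LiN(i-Pr)2 in THF at −78 °C, if needed transmetalated with ZnCl2 to stabilise the aldolate, and treated with 5. The aldehyde again approaches anti to the dithianyl group, and the sequence comes back to the route at 8.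

Step 5. Exo selectivity may erode: the acid needed to ionise the weakly donating, twisted 4-benzyloxy ring may also re-ionise the closed benzylic ethers, letting an aryl group drift to the endo position, or ring A may close sluggishly. The fallback sets out from 10 and reverses the order of the last two operations. Hydrogenolysis (H2, Pd/C, EtOAc) first gives the free-phenol pentaol F4. With the para-hydroxyl free, C7 ionises through a para-quinone methide under much weaker acid (catalytic pyridinium p-toluenesulfonate, CH2Cl2), so ring A closes under kinetic control. Only the trimethoxyphenyl carbinol then needs a brief exposure to p-TsOH to close ring B. This path comes back to the route at 12 and bypasses 11.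

Step 3. The β-hydroxy lactone may degrade under the Lewis-acidic mercury conditions (dehydration, retro-aldol or loss of the menthyl acetal) before the hindered dithioketal is fully hydrolysed. The fallback sets out from 8 and reduces first. LiAlH4 in THF leaves the dithiane intact and gives the dithianyl triol F2 with loss of menthol. Alkylative hydrolysis of the robust triol (MeI, CaCO3, MeCN–H2O, 40 °C) gives the hydroxy ketone F3, which should sit largely as its cyclic hemiketals. NaBH4 in MeOH reduces F3 through its open form and comes back to the route at 10.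

Further compounds
F1 | step 2 | (4S,5S)-4-{2-[4-(benzyloxy)-3,5-dimethoxyphenyl]-1,3-dithian-2-yl}-5-[(1S,2R,5S)-menthyloxy]dihydrofuran-2(3H)-one | O=C1O[C@H](O[C@H]2C[C@@H](C)CC[C@@H]2C(C)C)[C@@H](C2(c3cc(OC)c(OCc4ccccc4)c(OC)c3)SCCCS2)C1
F2 | step 3 | (2S,3S)-2-{2-[4-(benzyloxy)-3,5-dimethoxyphenyl]-1,3-dithian-2-yl}-3-[hydroxy(3,4,5-trimethoxyphenyl)methyl]butane-1,4-diol | OC[C@@H](C1(c2cc(OC)c(OCc3ccccc3)c(OC)c2)SCCCS1)[C@@H](CO)C(O)c1cc(OC)c(OC)c(OC)c1
F3 | step 3 | (2S,3S)-1-[4-(benzyloxy)-3,5-dimethoxyphenyl]-4-hydroxy-2,3-bis(hydroxymethyl)-4-(3,4,5-trimethoxyphenyl)butan-1-one (open form of its cyclic hemiketals) | OC[C@@H](C(=O)c1cc(OC)c(OCc2ccccc2)c(OC)c1)[C@@H](CO)C(O)c1cc(OC)c(OC)c(OC)c1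
F4 | step 5 | (2S,3S)-1-(4-hydroxy-3,5-dimethoxyphenyl)-2,3-bis(hydroxymethyl)-4-(3,4,5-trimethoxyphenyl)butane-1,4-diol | OC[C@@H](C(O)c1cc(OC)c(O)c(OC)c1)[C@@H](CO)C(O)c1cc(OC)c(OC)c(OC)c1
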